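**Plan**

- Numbering: ring C1 carries the side chain, C2 is CH2, C3 CHOH, C4 C(CH3)OH, C5 C=O, C6 CH–O-acyl; side chain C7(=CH2)–C8(=O)–C9H=C10H–C11(CH3)2OOH.
- Cuts, outermost first: C11–OOH (ene reaction), C10=C11 and C8–C9 (metathesis, allyl addition), the C7 methylene, C1–C7 (as a C1=C7 olefination), the C6 ester, and last the ring bond C2–C3.
- Enabling feature: C3–C6 with their four oxygens are C1–C4 of a 2-C-methylhexopyranose, C2 is its C6 and C1 its C5, so the cyclohexane (the only ring) is the pyranose of a 6-deoxyhex-5-enopyranoside re-closed through carbon.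
- Forward: methyl β-D-galactopyranoside → 2-C-methyl-L-lyxo-hex-5-enopyranoside (steps 1–11) → cyclohexanone (step 12) → chain grown outward from the C1 ketone (C7–C8, C7 methylene, C9–C10, C11) → C5 ketone, C6 ester → hydroperoxide last.
- Stereochemistry: C6 is galactose C-4; C4 (and the temporary C5 carbinol) come from a dihydroxylation anti to the anomeric and C-4 oxygens; C3 from the carbocyclisation; C1 from hydrogenation directed by the C3 hydroxyl.

Key step: step 12

Remark: sugars carry carbohydrate numbering and carbocycles the numbering of the plan; reagents are given by name and SMILES, and only route compounds and starting materials whose carbons enter the target are numbered.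
Remark: the methyl group is brought in before the C-2/C-3 oxygens are set, because carbon delivery to the β-face of a galacto-configured 2-ulose (syn-axial to O-4) is not expected to be selective; the β-glycoside is used so that both allylic oxygens lie on one face in step 7.
Remark: 19 is an E/Z mixture and 26, 28, 29 are C8 epimer mixtures; each converges later, so no descriptor is given there.

**Route**

Step 1
Reactants: 1 methyl β-D-galactopyranoside
Product: 2 methyl 4,6-O-[(S)-4-methoxybenzylidene]-β-D-galactopyranoside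
Conditions: 4-MeOC6H4CH(OMe)2, CSA (cat.), MeCN, 50 °C
Reagents that add atoms: 4-methoxybenzaldehyde dimethyl acetal, COc1ccc(cc1)C(OC)OC
Why: Acid-catalysed transacetalisation should tie O-4 and O-6 into the thermodynamic six-membered arylidene acetal (aryl equatorial, acetal carbon S), leaving only the 2,3-diol free.

Step 2
Reactants: 2 methyl 4,6-O-[(S)-4-methoxybenzylidene]-β-D-galactopyranoside
Product: 4 methyl 3-O-benzoyl-4,6-O-(4-methoxybenzylidene)-β-D-galactopyranoside, via 2,3-O-dibutylstannylene acetal 3 (not isolated)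
Conditions: Bu2SnO, toluene, reflux (Dean–Stark); then BzCl, 0 °C → rt
Reagents that add atoms: dibutyltin oxide (tin unit only in 3), CCCC[Sn](=O)CCCC; benzoyl chloride, O=C(Cl)c1ccccc1
Why: Stannylene-acetal-mediated regioselective acylation, in which the equatorial O-3 next to the axial O-4 is the activated oxygen of 4,6-O-acetal galactosides, so O-2 stays free.

Step 3
Reactants: 4 methyl 3-O-benzoyl-4,6-O-(4-methoxybenzylidene)-β-D-galactopyranoside
Product: 5 methyl 3-O-benzoyl-4,6-O-(4-methoxybenzylidene)-β-D-lyxo-hexopyranosid-2-ulose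
Conditions: Dess–Martin periodinane, NaHCO3, CH2Cl2, rt
Reagents that add atoms: none
Why: Dess–Martin oxidation of the only free (secondary) hydroxyl gives the 2-ulose under buffered, non-basic conditions, so the 3-O-benzoyl ketone is not exposed to β-elimination.

Step 4
Reactants: 5 methyl 3-O-benzoyl-4,6-O-(4-methoxybenzylidene)-β-D-lyxo-hexopyranosid-2-ulose; 6 methylmagnesium bromide
Product: 8 methyl 4,6-O-(4-methoxybenzylidene)-2-C-methyl-β-D-talopyranoside, via 3-O-benzoyl tertiary alkoxide 7 (not isolated)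
Conditions: MeMgBr (4 equiv), THF, −78 → 0 °C; aq NH4Cl
Reagents that add atoms: methylmagnesium bromide (6), C[Mg]Br
Why: Grignard 1,2-addition should occur from the α-face (equatorial attack, the β-face being screened by the syn-axial O-4 and no axial anomeric group lying below) to give the axial tertiary alkoxide cis to O-3, after which excess reagent cleaves the benzoate by double addition; this C-2 centre only has to be cis to O-3, since it is removed in step 6.

Step 5
Reactants: 8 methyl 4,6-O-(4-methoxybenzylidene)-2-C-methyl-β-D-talopyranoside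
Product: 9 methyl 4,6-O-(4-methoxybenzylidene)-2-C-methyl-2,3-O-thiocarbonyl-β-D-talopyranoside
Conditions: 1,1'-thiocarbonyldiimidazole, DMAP (cat.), toluene, 90 °C
Reagents that add atoms: 1,1'-thiocarbonyldiimidazole, S=C(n1ccnc1)n1ccnc1
Why: Thiocarbonyl transfer closes the five-membered cyclic thionocarbonate on the cis (axial/equatorial) 2,3-diol, the first half of a Corey–Winter olefination.

Step 6
Reactants: 9 methyl 4,6-O-(4-methoxybenzylidene)-2-C-methyl-2,3-O-thiocarbonyl-β-D-talopyranoside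
Product: 10 methyl 2,3-dideoxy-4,6-O-(4-methoxybenzylidene)-2-C-methyl-β-D-threo-hex-2-enopyranoside
Conditions: P(OMe)3, 110 °C
Reagents that add atoms: none
Why: Corey–Winter olefination, in which the phosphite abstracts sulfur and the cyclic carbene loses CO2 by stereospecific syn cycloreversion, giving the trisubstituted ring alkene with the methyl group on an sp2 C-2.

Step 7
Reactants: 10 methyl 2,3-dideoxy-4,6-O-(4-methoxybenzylidene)-2-C-methyl-β-D-threo-hex-2-enopyranoside
Product: 11 methyl 4,6-O-(4-methoxybenzylidene)-2-C-methyl-β-D-gulopyranoside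
Conditions: OsO4 (cat.), NMO, acetone–H2O (4:1), rt
Reagents that add atoms: osmium tetroxide (catalytic), O=[Os](=O)(=O)=O; N-methylmorpholine N-oxide, C[N+]1([O-])CCOCC1; water, O
Why: Upjohn dihydroxylation should take place on the α-face, anti to both allylic oxygens on the β-face (anomeric methoxy and O-4 of the cis-fused acetal), setting in one suprafacial event the tertiary C-2 carbinol (O down, methyl up) and the C-3 carbinol, i.e. the gulo configuration.

Step 8
Reactants: 11 methyl 4,6-O-(4-methoxybenzylidene)-2-C-methyl-β-D-gulopyranoside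
Product: 12 methyl 2,3-O-isopropylidene-4,6-O-(4-methoxybenzylidene)-2-C-methyl-β-D-gulopyranoside
Conditions: 2-methoxypropene, PPTS (cat.), CH2Cl2, 0 °C → rt
Reagents that add atoms: 2-methoxypropene, COC(C)=C
Why: Acid-catalysed ketalisation with an enol ether converts the cis tertiary/secondary diol into the cis-fused dioxolane under anhydrous conditions that the arylidene acetal tolerates.

Step 9
Reactants: 12 methyl 2,3-O-isopropylidene-4,6-O-(4-methoxybenzylidene)-2-C-methyl-β-D-gulopyranoside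
Product: 13 methyl 2,3-O-isopropylidene-4-O-(4-methoxybenzyl)-2-C-methyl-β-D-gulopyranoside
Conditions: DIBAL-H (3 equiv), CH2Cl2–toluene, −40 → 0 °C; Rochelle salt
Reagents that add atoms: none
Why: Regioselective reductive opening of an arylidene acetal, in which aluminium should bind the less hindered O-6, the C–O6 bond ionise and hydride quench the oxocarbenium ion, leaving the PMB ether on O-4 and the primary hydroxyl free.

Step 10
Reactants: 13 methyl 2,3-O-isopropylidene-4-O-(4-methoxybenzyl)-2-C-methyl-β-D-gulopyranoside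
Product: 14 methyl 6-deoxy-6-iodo-2,3-O-isopropylidene-4-O-(4-methoxybenzyl)-2-C-methyl-β-D-gulopyranoside
Conditions: I2, PPh3, imidazole, toluene, 70 °C
Reagents that add atoms: iodine, II
Why: Phosphonium-mediated (Appel-type) substitution converts the only free, primary hydroxyl into the iodide by SN2.

Step 11
Reactants: 14 methyl 6-deoxy-6-iodo-2,3-O-isopropylidene-4-O-(4-methoxybenzyl)-2-C-methyl-β-D-gulopyranoside
Product: 15 methyl 6-deoxy-2,3-O-isopropylidene-4-O-(4-methoxybenzyl)-2-C-methyl-α-L-lyxo-hex-5-enopyranoside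
Conditions: t-BuOK, THF, 0 °C → rt
Reagents that add atoms: none
Why: Base-induced E2 dehydrohalogenation (H-5 and iodide) gives the exocyclic enol ether, ethers and ketals being inert to tert-butoxide.

Step 12
Reactants: 15 methyl 6-deoxy-2,3-O-isopropylidene-4-O-(4-methoxybenzyl)-2-C-methyl-α-L-lyxo-hex-5-enopyranoside
Product: 17 (3R,4S,5R,6R)-3-hydroxy-4,5-(isopropylidenedioxy)-6-(4-methoxybenzyloxy)-4-methylcyclohexan-1-one, via acyclic mercurio ketoaldehyde 16 (not isolated)
Conditions: Hg(OCOCF3)2 (5 mol%), acetone–H2O (4:1), rt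
Reagents that add atoms: water, O; mercury(II) trifluoroacetate (mercury unit only in 16), O=C(O[Hg]OC(=O)C(F)(F)F)C(F)(F)F
Why: Hg(II) adds to the electron-rich exocyclic enol ether (oxymercuration), the C-5 hemiketal collapses with opening of the pyranose and loss of methanol to the acyclic C-6-mercurio 5-keto aldehyde 16, and its mercury enolate adds to the aldehyde carbon, forming the ring bond C2–C3 of the target. The closest known reaction type is the Ferrier carbocyclisation of 6-deoxyhex-5-enopyranosides to β-hydroxycyclohexanones, applied here to a 2-C-methyl substrate. The cyclohexanone closes in the 6-(enolendo)-exo-trig aldol mode through a chair with the PMB ether, O-3 and the C-2 methyl equatorial and the tertiary oxygen axial, an arrangement the cis-fused acetonide accommodates. The one new stereocentre, C3, is substrate-controlled: the aldehyde oxygen takes the axial position anti to the neighbouring axial C–O bond, placing the hydroxyl trans to the oxygen on sugar C-3 and anti to the tertiary oxygen, as is usual for lyxo (manno-type) substrates. The step needs this facial selectivity on the aldehyde and no β-elimination of the ketol; the L-lyxo arrangement fixed in step 7 should secure the first and the near-neutral catalytic conditions the second.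

Step 13
Reactants: 17 (3R,4S,5R,6R)-3-hydroxy-4,5-(isopropylidenedioxy)-6-(4-methoxybenzyloxy)-4-methylcyclohexan-1-one; 18 triethyl phosphonoacetate
Product: 19 ethyl 2-[(3R,4S,5R,6S)-3-hydroxy-4,5-(isopropylidenedioxy)-6-(4-methoxybenzyloxy)-4-methylcyclohexylidene]acetate (E/Z)
Conditions: (EtO)2P(O)CH2CO2Et, LiCl, DBU, MeCN, 0 °C → rt
Reagents that add atoms: triethyl phosphonoacetate (18), CCOC(=O)CP(=O)(OCC)OCC
Why: Horner–Wadsworth–Emmons olefination under Masamune–Roush conditions, where the lithium-chelated phosphonate is deprotonated by the amidine so that the ketol is not converted into its alkoxide and the activated α-alkoxy ketone should react near room temperature; alkene geometry is of no consequence because C7 becomes CH2.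

Step 14
Reactants: 19 ethyl 2-[(3R,4S,5R,6S)-3-hydroxy-4,5-(isopropylidenedioxy)-6-(4-methoxybenzyloxy)-4-methylcyclohexylidene]acetate
Product: 20 ethyl 2-[(1S,3R,4S,5R,6S)-3-hydroxy-4,5-(isopropylidenedioxy)-6-(4-methoxybenzyloxy)-4-methylcyclohexyl]acetate
Conditions: [Ir(cod)(PCy3)(py)]PF6 (10 mol%), H2 (1 atm), CH2Cl2, rt
Reagents that add atoms: none
Why: Hydroxyl-directed homogeneous hydrogenation with Crabtree's catalyst, in which iridium bound to the axial C3 hydroxyl on the β-face delivers H2 to that face of the exocyclic alkene, so H-1 is cis to the hydroxyl and the acetate arm trans (1S).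

Step 15
Reactants: 20 ethyl 2-[(1S,3R,4S,5R,6S)-3-hydroxy-4,5-(isopropylidenedioxy)-6-(4-methoxybenzyloxy)-4-methylcyclohexyl]acetate
Product: 21 ethyl 2-[(1S,3R,4R,5R,6S)-3-(tert-butyldimethylsilyloxy)-4,5-(isopropylidenedioxy)-6-(4-methoxybenzyloxy)-4-methylcyclohexyl]acetate
Conditions: TBSOTf, 2,6-lutidine, CH2Cl2, −78 → 0 °C
Reagents that add atoms: tert-butyldimethylsilyl trifluoromethanesulfonate, CC(C)(C)[Si](C)(C)OS(=O)(=O)C(F)(F)F
Why: Silyl triflate/lutidine silylation protects the hindered axial C3 hydroxyl as the TBS ether that has to outlast steps 16–23.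

Step 16
Reactants: 21 ethyl 2-[(1S,3R,4R,5R,6S)-3-(tert-butyldimethylsilyloxy)-4,5-(isopropylidenedioxy)-6-(4-methoxybenzyloxy)-4-methylcyclohexyl]acetate
Product: 22 2-[(1S,3R,4R,5R,6S)-3-(tert-butyldimethylsilyloxy)-4,5-(isopropylidenedioxy)-6-(4-methoxybenzyloxy)-4-methylcyclohexyl]acetaldehyde
Conditions: DIBAL-H (1.1 equiv), CH2Cl2, −78 °C; MeOH, Rochelle salt
Reagents that add atoms: none
Why: Low-temperature DIBAL-H half-reduction stops at the aluminium hemiacetal, which releases the aldehyde on work-up, no other reducible group being present.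

Step 17
Reactants: 22 2-[(1S,3R,4R,5R,6S)-3-(tert-butyldimethylsilyloxy)-4,5-(isopropylidenedioxy)-6-(4-methoxybenzyloxy)-4-methylcyclohexyl]acetaldehyde; 23 formaldehyde
Product: 24 2-[(1S,3R,4R,5R,6S)-3-(tert-butyldimethylsilyloxy)-4,5-(isopropylidenedioxy)-6-(4-methoxybenzyloxy)-4-methylcyclohexyl]prop-2-enal
Conditions: 37% aq CH2O, pyrrolidine (10 mol%), propionic acid (10 mol%), i-PrOH, 45 °C
Reagents that add atoms: formaldehyde (23), C=O
Why: Amine-catalysed α-methylenation of an aldehyde (Mannich-type condensation of the enamine with formaldehyde, then elimination) installs the C7 methylene without touching C1, which is β to the carbonyl.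

Step 18
Reactants: 24 2-[(1S,3R,4R,5R,6S)-3-(tert-butyldimethylsilyloxy)-4,5-(isopropylidenedioxy)-6-(4-methoxybenzyloxy)-4-methylcyclohexyl]prop-2-enal; 25 allylmagnesium bromide
Product: 26 2-[(1S,3R,4R,5R,6S)-3-(tert-butyldimethylsilyloxy)-4,5-(isopropylidenedioxy)-6-(4-methoxybenzyloxy)-4-methylcyclohexyl]hexa-1,5-dien-3-ol (C8 epimers)
Conditions: allylMgBr, Et2O–THF, −78 °C; aq NH4Cl
Reagents that add atoms: allylmagnesium bromide (25), C=CC[Mg]Br
Why: Grignard 1,2-addition of the allyl nucleophile to the enal forms C8–C9 without any α/γ ambiguity; the C8 configuration is irrelevant because this carbinol is oxidised in step 21.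

Step 19
Reactants: 26 2-[(1S,3R,4R,5R,6S)-3-(tert-butyldimethylsilyloxy)-4,5-(isopropylidenedioxy)-6-(4-methoxybenzyloxy)-4-methylcyclohexyl]hexa-1,5-dien-3-ol; 27 2-methyl-2-butene
Product: 28 2-[(1S,3R,4R,5R,6S)-3-(tert-butyldimethylsilyloxy)-4,5-(isopropylidenedioxy)-6-(4-methoxybenzyloxy)-4-methylcyclohexyl]-6-methylhepta-1,5-dien-3-ol (C8 epimers)
Conditions: Grubbs second-generation catalyst (5 mol%), 2-methyl-2-butene (excess), CH2Cl2, 40 °C
Reagents that add atoms: 2-methyl-2-butene (27), CC=C(C)C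
Why: Olefin cross-metathesis with excess 2-methyl-2-butene exchanges the terminal methylene for an isopropylidene group (prenyl installation), the 1,1-disubstituted C7 methylene being too hindered to take part.

Step 20
Reactants: 28 2-[(1S,3R,4R,5R,6S)-3-(tert-butyldimethylsilyloxy)-4,5-(isopropylidenedioxy)-6-(4-methoxybenzyloxy)-4-methylcyclohexyl]-6-methylhepta-1,5-dien-3-ol
Product: 29 2-[(1S,3R,4R,5R,6S)-3-(tert-butyldimethylsilyloxy)-4,5-dihydroxy-6-(4-methoxybenzyloxy)-4-methylcyclohexyl]-6-methylhepta-1,5-dien-3-ol (C8 epimers)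
Conditions: AcOH–H2O (4:1), 45 °C
Reagents that add atoms: none
Why: Acid hydrolysis of the isopropylidene ketal frees the C4/C5 diol, while the PMB ether and the TBS ether on the hindered neopentyl-type C3 oxygen should survive aqueous acetic acid.

Step 21
Reactants: 29 2-[(1S,3R,4R,5R,6S)-3-(tert-butyldimethylsilyloxy)-4,5-dihydroxy-6-(4-methoxybenzyloxy)-4-methylcyclohexyl]-6-methylhepta-1,5-dien-3-ol
Product: 30 2-[(1S,3R,4S,6S)-3-(tert-butyldimethylsilyloxy)-4-hydroxy-6-(4-methoxybenzyloxy)-4-methyl-5-oxocyclohexyl]-6-methylhepta-1,5-dien-3-one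
Conditions: IBX (4 equiv), DMSO, rt
Reagents that add atoms: none
Why: IBX oxidises both secondary alcohols (C5 and C8) to ketones in one operation without cleaving the C4/C5 glycol and without base, so the tertiary C4 hydroxyl is kept and the β,γ-unsaturated C8 ketone is not drawn into conjugation.

Step 22
Reactants: 30 2-[(1S,3R,4S,6S)-3-(tert-butyldimethylsilyloxy)-4-hydroxy-6-(4-methoxybenzyloxy)-4-methyl-5-oxocyclohexyl]-6-methylhepta-1,5-dien-3-one
Product: 31 2-[(1S,3R,4S,6S)-3-(tert-butyldimethylsilyloxy)-4,6-dihydroxy-4-methyl-5-oxocyclohexyl]-6-methylhepta-1,5-dien-3-one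
Conditions: DDQ, CH2Cl2–pH 7 buffer (10:1), 0 °C → rt
Reagents that add atoms: none
Why: Oxidative cleavage of the PMB ether with DDQ (benzylic hydride abstraction, hydrolysis of the oxocarbenium ion) releases the C6 hydroxyl in the presence of the silyl ether and the alkenes.

Step 23
Reactants: 31 2-[(1S,3R,4S,6S)-3-(tert-butyldimethylsilyloxy)-4,6-dihydroxy-4-methyl-5-oxocyclohexyl]-6-methylhepta-1,5-dien-3-one; 32 isovaleryl chloride
Product: 33 C6 3-methylbutanoate of 31, (1S,3R,4S,6S)
Conditions: i-BuCOCl, pyridine, DMAP (cat.), CH2Cl2, 0 °C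
Reagents that add atoms: isovaleryl chloride (32), CC(C)CC(Cl)=O
Why: Pyridine/DMAP-mediated O-acylation esterifies the secondary C6 hydroxyl, the only acylable one, since the tertiary C4 hydroxyl is inert under these conditions and C3 is silylated.

Step 24
Reactants: 33 C6 3-methylbutanoate of 31
Product: 34 (1S,3R,4S,6S)-3,4-dihydroxy-4-methyl-1-(6-methyl-3-oxohepta-1,5-dien-2-yl)-5-oxocyclohex-6-yl 3-methylbutanoate
Conditions: HF·pyridine, THF–pyridine, 0 °C → rt
Reagents that add atoms: none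
Why: Fluoride-induced desilylation with buffered HF·pyridine removes the TBS group under mildly acidic conditions that should spare the ester, the α-ketol and the skipped enone.

Step 25
Reactants: 34 (1S,3R,4S,6S)-3,4-dihydroxy-4-methyl-1-(6-methyl-3-oxohepta-1,5-dien-2-yl)-5-oxocyclohex-6-yl 3-methylbutanoate
Product: 35 CNP0239240.1, (1S,3R,4S,6S)-1-[(E)-6-hydroperoxy-6-methyl-3-oxohepta-1,4-dien-2-yl]-3,4-dihydroxy-4-methyl-5-oxocyclohex-6-yl 3-methylbutanoate
Conditions: O2, tetraphenylporphyrin (cat.), visible light, CH2Cl2, −20 → 0 °C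
Reagents that add atoms: oxygen, O=O
Why: Schenck ene reaction of singlet oxygen with the trisubstituted alkene, in which abstraction of a C9 hydrogen (activated by the adjacent carbonyl and on the more substituted side of the olefin) should predominate, giving the tertiary hydroperoxide with the alkene shifted into conjugation as the E isomer; the electron-poor C7 methylene does not react.

**Compound list**

1 | methyl β-D-galactopyranoside | OC[C@H]1O[C@@H](OC)[C@H](O)[C@@H](O)[C@H]1O | starting material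
2 | methyl 4,6-O-[(S)-4-methoxybenzylidene]-β-D-galactopyranoside | COc1ccc(cc1)[C@H]2OC[C@H]3O[C@@H](OC)[C@H](O)[C@@H](O)[C@H]3O2 | intermediate
3 | methyl 2,3-O-dibutylstannylene-4,6-O-(4-methoxybenzylidene)-β-D-galactopyranoside | COc1ccc(cc1)[C@H]2OC[C@H]3O[C@@H](OC)[C@@H]4O[Sn](CCCC)(CCCC)O[C@H]4[C@H]3O2 | intermediate
4 | methyl 3-O-benzoyl-4,6-O-(4-methoxybenzylidene)-β-D-galactopyranoside | COc1ccc(cc1)[C@H]2OC[C@H]3O[C@@H](OC)[C@H](O)[C@@H](OC(=O)c4ccccc4)[C@H]3O2 | intermediate
5 | methyl 3-O-benzoyl-4,6-O-(4-methoxybenzylidene)-β-D-lyxo-hexopyranosid-2-ulose | COc1ccc(cc1)[C@H]2OC[C@H]3O[C@@H](OC)C(=O)[C@@H](OC(=O)c4ccccc4)[C@H]3O2 | intermediate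
6 | methylmagnesium bromide | C[Mg]Br | starting material
7 | bromomagnesium 2-alkoxide of methyl 3-O-benzoyl-4,6-O-(4-methoxybenzylidene)-2-C-methyl-β-D-talopyranoside | COc1ccc(cc1)[C@H]2OC[C@H]3O[C@@H](OC)[C@@](C)(O[Mg]Br)[C@@H](OC(=O)c4ccccc4)[C@H]3O2 | intermediate
8 | methyl 4,6-O-(4-methoxybenzylidene)-2-C-methyl-β-D-talopyranoside | COc1ccc(cc1)[C@H]2OC[C@H]3O[C@@H](OC)[C@@](C)(O)[C@@H](O)[C@H]3O2 | intermediate
9 | methyl 4,6-O-(4-methoxybenzylidene)-2-C-methyl-2,3-O-thiocarbonyl-β-D-talopyranoside | COc1ccc(cc1)[C@H]2OC[C@H]3O[C@@H](OC)[C@@]4(C)OC(=S)O[C@H]4[C@H]3O2 | intermediate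
10 | methyl 2,3-dideoxy-4,6-O-(4-methoxybenzylidene)-2-C-methyl-β-D-threo-hex-2-enopyranoside | COc1ccc(cc1)[C@H]2OC[C@H]3O[C@@H](OC)C(C)=C[C@H]3O2 | intermediate
11 | methyl 4,6-O-(4-methoxybenzylidene)-2-C-methyl-β-D-gulopyranoside | COc1ccc(cc1)[C@H]2OC[C@H]3O[C@@H](OC)[C@](C)(O)[C@H](O)[C@H]3O2 | intermediate
12 | methyl 2,3-O-isopropylidene-4,6-O-(4-methoxybenzylidene)-2-C-methyl-β-D-gulopyranoside | COc1ccc(cc1)[C@H]2OC[C@H]3O[C@@H](OC)[C@]4(C)OC(C)(C)O[C@@H]4[C@H]3O2 | intermediate
13 | methyl 2,3-O-isopropylidene-4-O-(4-methoxybenzyl)-2-C-methyl-β-D-gulopyranoside | OC[C@H]1O[C@@H](OC)[C@]2(C)OC(C)(C)O[C@@H]2[C@H]1OCc3ccc(OC)cc3 | intermediate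
14 | methyl 6-deoxy-6-iodo-2,3-O-isopropylidene-4-O-(4-methoxybenzyl)-2-C-methyl-β-D-gulopyranoside | IC[C@H]1O[C@@H](OC)[C@]2(C)OC(C)(C)O[C@@H]2[C@H]1OCc3ccc(OC)cc3 | intermediate
15 | methyl 6-deoxy-2,3-O-isopropylidene-4-O-(4-methoxybenzyl)-2-C-methyl-α-L-lyxo-hex-5-enopyranoside | C=C1O[C@@H](OC)[C@]2(C)OC(C)(C)O[C@@H]2[C@H]1OCc3ccc(OC)cc3 | intermediate
16 | 6-deoxy-2,3-O-isopropylidene-4-O-(4-methoxybenzyl)-2-C-methyl-6-(trifluoroacetoxymercurio)-aldehydo-L-lyxo-hexos-5-ulose | O=C[C@]1(C)OC(C)(C)O[C@@H]1[C@@H](OCc2ccc(OC)cc2)C(=O)C[Hg]OC(=O)C(F)(F)F | intermediate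
17 | (3R,4S,5R,6R)-3-hydroxy-4,5-(isopropylidenedioxy)-6-(4-methoxybenzyloxy)-4-methylcyclohexan-1-one | O=C1C[C@@H](O)[C@]2(C)OC(C)(C)O[C@@H]2[C@H]1OCc3ccc(OC)cc3 | intermediate
18 | triethyl phosphonoacetate | CCOC(=O)CP(=O)(OCC)OCC | starting material
19 | ethyl 2-[(3R,4S,5R,6S)-3-hydroxy-4,5-(isopropylidenedioxy)-6-(4-methoxybenzyloxy)-4-methylcyclohexylidene]acetate (E/Z) | CCOC(=O)C=C1C[C@@H](O)[C@]2(C)OC(C)(C)O[C@@H]2[C@H]1OCc3ccc(OC)cc3 | intermediate
20 | ethyl 2-[(1S,3R,4S,5R,6S)-3-hydroxy-4,5-(isopropylidenedioxy)-6-(4-methoxybenzyloxy)-4-methylcyclohexyl]acetate | CCOC(=O)C[C@@H]1C[C@@H](O)[C@]2(C)OC(C)(C)O[C@@H]2[C@H]1OCc3ccc(OC)cc3 | intermediate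
21 | ethyl 2-[(1S,3R,4R,5R,6S)-3-(tert-butyldimethylsilyloxy)-4,5-(isopropylidenedioxy)-6-(4-methoxybenzyloxy)-4-methylcyclohexyl]acetate | CCOC(=O)C[C@@H]1C[C@@H](O[Si](C)(C)C(C)(C)C)[C@]2(C)OC(C)(C)O[C@@H]2[C@H]1OCc3ccc(OC)cc3 | intermediate
22 | 2-[(1S,3R,4R,5R,6S)-3-(tert-butyldimethylsilyloxy)-4,5-(isopropylidenedioxy)-6-(4-methoxybenzyloxy)-4-methylcyclohexyl]acetaldehyde | O=CC[C@@H]1C[C@@H](O[Si](C)(C)C(C)(C)C)[C@]2(C)OC(C)(C)O[C@@H]2[C@H]1OCc3ccc(OC)cc3 | intermediate
23 | formaldehyde | C=O | starting material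
24 | 2-[(1S,3R,4R,5R,6S)-3-(tert-butyldimethylsilyloxy)-4,5-(isopropylidenedioxy)-6-(4-methoxybenzyloxy)-4-methylcyclohexyl]prop-2-enal | C=C(C=O)[C@@H]1C[C@@H](O[Si](C)(C)C(C)(C)C)[C@]2(C)OC(C)(C)O[C@@H]2[C@H]1OCc3ccc(OC)cc3 | intermediate
25 | allylmagnesium bromide | C=CC[Mg]Br | starting material
26 | 2-[(1S,3R,4R,5R,6S)-3-(tert-butyldimethylsilyloxy)-4,5-(isopropylidenedioxy)-6-(4-methoxybenzyloxy)-4-methylcyclohexyl]hexa-1,5-dien-3-ol (C8 epimers) | C=CCC(O)C(=C)[C@@H]1C[C@@H](O[Si](C)(C)C(C)(C)C)[C@]2(C)OC(C)(C)O[C@@H]2[C@H]1OCc3ccc(OC)cc3 | intermediate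
27 | 2-methyl-2-butene | CC=C(C)C | starting material
28 | 2-[(1S,3R,4R,5R,6S)-3-(tert-butyldimethylsilyloxy)-4,5-(isopropylidenedioxy)-6-(4-methoxybenzyloxy)-4-methylcyclohexyl]-6-methylhepta-1,5-dien-3-ol (C8 epimers) | CC(C)=CCC(O)C(=C)[C@@H]1C[C@@H](O[Si](C)(C)C(C)(C)C)[C@]2(C)OC(C)(C)O[C@@H]2[C@H]1OCc3ccc(OC)cc3 | intermediate
29 | 2-[(1S,3R,4R,5R,6S)-3-(tert-butyldimethylsilyloxy)-4,5-dihydroxy-6-(4-methoxybenzyloxy)-4-methylcyclohexyl]-6-methylhepta-1,5-dien-3-ol (C8 epimers) | CC(C)=CCC(O)C(=C)[C@@H]1C[C@@H](O[Si](C)(C)C(C)(C)C)[C@](C)(O)[C@H](O)[C@H]1OCc2ccc(OC)cc2 | intermediate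
30 | 2-[(1S,3R,4S,6S)-3-(tert-butyldimethylsilyloxy)-4-hydroxy-6-(4-methoxybenzyloxy)-4-methyl-5-oxocyclohexyl]-6-methylhepta-1,5-dien-3-one | CC(C)=CCC(=O)C(=C)[C@@H]1C[C@@H](O[Si](C)(C)C(C)(C)C)[C@](C)(O)C(=O)[C@H]1OCc2ccc(OC)cc2 | intermediate
31 | 2-[(1S,3R,4S,6S)-3-(tert-butyldimethylsilyloxy)-4,6-dihydroxy-4-methyl-5-oxocyclohexyl]-6-methylhepta-1,5-dien-3-one | CC(C)=CCC(=O)C(=C)[C@@H]1C[C@@H](O[Si](C)(C)C(C)(C)C)[C@](C)(O)C(=O)[C@H]1O | intermediate
32 | isovaleryl chloride (3-methylbutanoyl chloride) | CC(C)CC(Cl)=O | starting material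
33 | C6 3-methylbutanoate of 31, (1S,3R,4S,6S) | CC(C)=CCC(=O)C(=C)[C@@H]1C[C@@H](O[Si](C)(C)C(C)(C)C)[C@](C)(O)C(=O)[C@H]1OC(=O)CC(C)C | intermediate
34 | (1S,3R,4S,6S)-3,4-dihydroxy-4-methyl-1-(6-methyl-3-oxohepta-1,5-dien-2-yl)-5-oxocyclohex-6-yl 3-methylbutanoate | CC(C)=CCC(=O)C(=C)[C@@H]1C[C@@H](O)[C@](C)(O)C(=O)[C@H]1OC(=O)CC(C)C | intermediate
35 | CNP0239240.1, (1S,3R,4S,6S)-1-[(E)-6-hydroperoxy-6-methyl-3-oxohepta-1,4-dien-2-yl]-3,4-dihydroxy-4-methyl-5-oxocyclohex-6-yl 3-methylbutanoate | C=C(C(=O)/C=C/C(C)(C)OO)[C@@H]1C[C@@H](O)[C@](C)(O)C(=O)[C@H]1OC(=O)CC(C)C | target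

**Totals**

Total step count: 25. Longest linear sequence: 25 steps (from 1; all other inputs are commercial).

**Steps most likely to fail**

1. Step 13. Before olefination is complete, the base may open ketol 17 by retro-aldol reaction or dehydrate it to the enone. Fallback, from 17 back to 19: the hydroxyl is masked first with Et3SiCl and imidazole in DMF to give the C3 triethylsilyl ether of the ketone F1. F1 is olefinated with the sodium salt of 18 (NaH, THF, 0 °C) to the silylated enoate F2. HF·pyridine in THF–pyridine then frees the C3 hydroxyl and the route is rejoined at 19.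

2. Step 14. The hindered, electron-poor enoate may be hydrogenated sluggishly, and hydroxyl direction may be lost to competing coordination of the ester. Fallback, from 19 to 22: 19 is reduced with DIBAL-H (CH2Cl2, −78 °C) to the allylic alcohol F3, an electron-rich alkene with two hydroxyl anchors. F3 is hydrogenated under the same iridium catalysis to the saturated diol F4. TEMPO/PhI(OAc)2 oxidises only the primary alcohol, giving the hydroxy aldehyde F5. Silylation (TBSOTf, 2,6-lutidine, −78 °C) then gives 22, so 20 and 21 are bypassed.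

3. Step 25. Hydrogen abstraction from the gem-dimethyl group may compete, giving the secondary hydroperoxide with an isopropenyl end. Fallback, from 34 to 35: oxygen is introduced through a radical chain in which only the doubly activated C9–H bond can react. 34 is stirred under O2 (1 atm) with catalytic N-hydroxyphthalimide in MeCN at 35–40 °C. The N-oxyl radical abstracts a C9 hydrogen, the delocalised keto-allyl radical is trapped by triplet oxygen at the tertiary terminus C11, where enone conjugation is kept, and hydrogen return gives 35 directly without any further isolated compound (F0).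

**Further compounds**

F1 | step 13 | C3 triethylsilyl ether of ketone 17 | O=C1C[C@@H](O[Si](CC)(CC)CC)[C@]2(C)OC(C)(C)O[C@@H]2[C@H]1OCc3ccc(OC)cc3
F2 | step 13 | C3 triethylsilyl ether of enoate 19 (E/Z) | CCOC(=O)C=C1C[C@@H](O[Si](CC)(CC)CC)[C@]2(C)OC(C)(C)O[C@@H]2[C@H]1OCc3ccc(OC)cc3
F3 | step 14 | 2-[(3R,4S,5R,6S)-3-hydroxy-4,5-(isopropylidenedioxy)-6-(4-methoxybenzyloxy)-4-methylcyclohexylidene]ethanol (E/Z) | OCC=C1C[C@@H](O)[C@]2(C)OC(C)(C)O[C@@H]2[C@H]1OCc3ccc(OC)cc3
F4 | step 14 | 2-[(1R,3R,4S,5R,6S)-3-hydroxy-4,5-(isopropylidenedioxy)-6-(4-methoxybenzyloxy)-4-methylcyclohexyl]ethanol | OCC[C@@H]1C[C@@H](O)[C@]2(C)OC(C)(C)O[C@@H]2[C@H]1OCc3ccc(OC)cc3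
F5 | step 14 | 2-[(1S,3R,4S,5R,6S)-3-hydroxy-4,5-(isopropylidenedioxy)-6-(4-methoxybenzyloxy)-4-methylcyclohexyl]acetaldehyde | O=CC[C@@H]1C[C@@H](O)[C@]2(C)OC(C)(C)O[C@@H]2[C@H]1OCc3ccc(OC)cc3
F0 | step 25 | none | none
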